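**Retrosynthetic overview**
- The plan rests on the C1–C2 bond of the ten-membered carbocycle: C1 is the hydrogen-bearing sp2 end of the E-trisubstituted C1=C10 alkene and C2 is an unfunctionalised ring methylene, so this bond can be made last by sp2–sp3 coupling with the alkene geometry already fixed.
- Endgame: the C6 ester is cut to a protected 4-hydroxybenzoic acid, and the oxirane (C4, C5, O) is traced back to the 4E alkene by epoxidation directed by the free C6 hydroxyl.
- Ring closure: hydroboration of the terminal C2=C3 alkene and intramolecular B-alkyl Suzuki–Miyaura coupling with the C1 vinyl iodide.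
- Open chain: the C10=C1 iodoalkene comes from a terminal alkyne by methylalumination–iodination, C8–C9 from asymmetric propargylation of the C8 aldehyde, and C6–C7 from an Evans syn-aldol of an isovaleryl imide with (E)-3-methylpenta-2,4-dienal.
- Order of ring formation: carbocycle first (step 11), oxirane second (step 13).

Key step: step 11

Remark (assumption): in step 8, (R)-TRIP is taken to deliver the propargyl group to the Re face of the aldehyde, the sense known for simple aldehydes. Germacrane numbering is used throughout (ring C1–C10, C14 methyl on C10, C15 methyl on C4, isopropyl on C7).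

**Step 1**
Reactants: 1 (S)-4-benzyl-1,3-oxazolidin-2-one; 2 isovaleryl chloride
Product: 3 (S)-4-benzyl-3-(3-methylbutanoyl)-1,3-oxazolidin-2-one
Conditions: n-BuLi, THF, −78 °C; then 2, −78 to 0 °C
Reagents that add atoms: none
Why: N-acylation of the lithiated oxazolidinone by the acid chloride is the standard Evans imide formation and creates no stereocentre.

**Step 2**
Reactants: 4 (E)-3-methylpent-2-en-4-yn-1-ol
Product: 5 (E)-3-methylpenta-2,4-dien-1-ol
Conditions: H2 (1 atm), Pd/CaCO3 poisoned with Pb(OAc)2, quinoline, Et2O, 0 °C to rt, stopped after one equivalent of H2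
Reagents that add atoms: none
Why: Lindlar semi-hydrogenation should stop at the vinyl group because the poisoned palladium surface binds the terminal alkyne much more strongly than the diene, and the E-trisubstituted alkene is not touched.

**Step 3**
Reactants: 5 (E)-3-methylpenta-2,4-dien-1-ol
Product: 6 (E)-3-methylpenta-2,4-dienal
Conditions: activated MnO2, CH2Cl2, rt; filtered and used as a solution
Reagents that add atoms: none
Why: allylic alcohol oxidation with MnO2 is selective for the allylic carbinol and should leave the diene geometry intact, and the volatile dienal is not concentrated.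

**Step 4**
Reactants: 3 (S)-4-benzyl-3-(3-methylbutanoyl)-1,3-oxazolidin-2-one; 6 (E)-3-methylpenta-2,4-dienal
Product: 8 (4S)-4-benzyl-3-[(2S,3R,4E)-3-hydroxy-5-methyl-2-(propan-2-yl)hepta-4,6-dienoyl]-1,3-oxazolidin-2-one, via dibutylboron Z-enolate 7 (not isolated)
Conditions: Bu2BOTf, iPr2NEt, CH2Cl2, −78 to 0 °C; then 6, −78 to 0 °C; pH 7 buffer, MeOH, H2O2, 0 °C
Reagents that add atoms: none
Why: Evans syn-aldol, in which the Z-boron enolate reacts through a Zimmerman–Traxler chair with the dipole-minimised (S)-benzyl auxiliary shielding one enolate face, so that C7 (S in this compound) and C6 (R) are set syn under auxiliary control.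

**Step 5**
Reactants: 8 the syn-aldol imide
Product: 9 (2S,3R,4E)-3-hydroxy-N-methoxy-N,5-dimethyl-2-(propan-2-yl)hepta-4,6-dienamide
Conditions: AlMe3, MeNH(OMe)·HCl, THF, −20 to 0 °C; aq. potassium sodium tartrate
Reagents that add atoms: N,O-dimethylhydroxylamine hydrochloride, CNOC.Cl
Why: Weinreb transamination, in which the aluminium amide is guided by the aluminium alkoxide of the free C6 hydroxyl to the exocyclic imide carbonyl, releases the auxiliary without epimerising C7.

**Step 6**
Reactants: 9 the β-hydroxy Weinreb amide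
Product: 10 (2S,3R,4E)-N-methoxy-N,5-dimethyl-2-(propan-2-yl)-3-(triethylsilyloxy)hepta-4,6-dienamide
Conditions: TESOTf, 2,6-lutidine, CH2Cl2, −78 °C
Reagents that add atoms: triethylsilyl triflate, CC[Si](CC)(CC)OS(=O)(=O)C(F)(F)F
Why: silyl ether formation with a silyl triflate and a hindered base is reliable on a crowded secondary alcohol, and the lutidine buffer protects the acid-sensitive dienyl carbinol.

**Step 7**
Reactants: 10 the silylated Weinreb amide
Product: 11 (2S,3R,4E)-5-methyl-2-(propan-2-yl)-3-(triethylsilyloxy)hepta-4,6-dienal (the C8 aldehyde)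
Conditions: iBu2AlH, THF, −78 °C; aq. potassium sodium tartrate; used crude
Reagents that add atoms: none
Why: Weinreb amide reduction stops at the aldehyde because the chelated tetrahedral aluminium intermediate survives until work-up, and at −78 °C the C7 centre should not epimerise.

**Step 8**
Reactants: 11 the C8 aldehyde; 12 allenylboronic acid pinacol ester
Product: 13 (3E,5R,6R,7R)-3-methyl-6-(propan-2-yl)-5-(triethylsilyloxy)deca-1,3-dien-9-yn-7-ol (the 8R homopropargylic alcohol in germacrane numbering)
Conditions: 12, (R)-TRIP [(R)-3,3′-bis(2,4,6-triisopropylphenyl)-1,1′-binaphthyl-2,2′-diyl hydrogen phosphate] (10 mol%), 4 Å molecular sieves, toluene, 0 °C; aqueous work-up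
Reagents that add atoms: none
Why: chiral phosphoric acid-catalysed asymmetric propargylation (allenylboration) runs through a six-membered SE2′ transition state in which the catalyst activates the boronate and directs attack to the Re face of the aldehyde, so C8 should be set as R by catalyst control over the weak intrinsic bias of the α-branched aldehyde.

**Step 9**
Reactants: 13 the homopropargylic alcohol
Product: 14 tert-butyldimethyl{[(3E,5R,6R,7R)-3-methyl-6-(propan-2-yl)-5-(triethylsilyloxy)deca-1,3-dien-9-yn-7-yl]oxy}silane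
Conditions: TBSOTf, 2,6-lutidine, CH2Cl2, −78 to 0 °C
Reagents that add atoms: tert-butyldimethylsilyl triflate, CC(C)(C)[Si](C)(C)OS(=O)(=O)C(F)(F)F
Why: silyl ether formation gives the robust C8 tert-butyldimethylsilyl ether beside the more labile C6 triethylsilyl ether, which is the differentiation the endgame needs.

**Step 10**
Reactants: 14 the bis-silylated dienyne
Product: 16 tert-butyl{[(3E,5R,6R,7R,9E)-10-iodo-3,9-dimethyl-6-(propan-2-yl)-5-(triethylsilyloxy)deca-1,3,9-trien-7-yl]oxy}dimethylsilane (the E-vinyl iodide), via E-alkenyldimethylalane 15 (not isolated)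
Conditions: AlMe3, Cp2ZrCl2 (25 mol%), CH2Cl2, 0 °C to rt; then I2, THF, −30 to 0 °C; aq. potassium sodium tartrate
Reagents that add atoms: trimethylaluminium, C[Al](C)C; iodine, II
Why: Negishi zirconium-catalysed methylalumination adds methyl and aluminium syn across the terminal alkyne with aluminium on the terminal carbon much faster than it touches alkenes, and iodinolysis with retention should give the E-iodoalkene with the C14 methyl on C10.

**Step 11**
Reactants: 16 the E-vinyl iodide with the terminal 1,3-diene
Product: 18 (1(10)E,4E,6R,7R,8R)-8-(tert-butyldimethylsilyloxy)-6-(triethylsilyloxy)germacra-1(10),4-diene, via B-alkyl-9-BBN borane 17 (not isolated)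
Conditions: 9-BBN, THF, 0 °C to rt; then slow addition (syringe pump) to PdCl2(dppf) (15 mol%), AsPh3, Cs2CO3, degassed DMF/THF/H2O, 40 °C, about 1 mM final concentration
Reagents that add atoms: none
Why: 9-BBN adds anti-Markovnikov to the only monosubstituted alkene (C2=C3) and places boron on C2 to give homoallylic borane 17; zerovalent palladium formed from PdCl2(dppf) then inserts into the C1–I bond with retention, the base-activated borate transfers the primary C2 alkyl group to palladium, and reductive elimination forms C1–C2. The closest known reaction type is the one-pot hydroboration and intramolecular B-alkyl Suzuki–Miyaura macrocyclisation of alkenyl vinyl iodides. The ten-membered carbocycle closes by intramolecular transmetalation to an eleven-membered alkyl(alkenyl)palladium ring that contracts on reductive elimination, which the wide bite angle of dppf favours over β-hydride elimination. No stereocentre is created, and C6, C7, C8 and both E alkenes are carried through unchanged because oxidative addition and reductive elimination are stereoretentive at sp2 carbon. The step needs hydroboration at C2=C3 only, which the bulk of 9-BBN secures against the trisubstituted C4=C5 and the iodoalkene, and it needs ring closure to outrun oligomerisation, which slow addition at high dilution and the conformational restriction by two E-trisubstituted alkenes and three contiguous branched centres should favour. The temperature is kept at or below 40 °C so that the (E,E)-cyclodeca-1,5-diene does not undergo Cope rearrangement.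

**Step 12**
Reactants: 18 the germacradiene bis-silyl ether
Product: 19 (1(10)E,4E,6R,7S,8R)-8-(tert-butyldimethylsilyloxy)germacra-1(10),4-dien-6-ol (same spatial arrangement; the C7 descriptor changes only by priority)
Conditions: HF·pyridine, excess pyridine, THF, 0 °C
Reagents that add atoms: none
Why: selective desilylation works because a triethylsilyl ether is cleaved by buffered HF·pyridine much faster than a secondary tert-butyldimethylsilyl ether, and the pyridine buffer should prevent acid-induced transannular cyclisation of the cyclodecadiene.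

**Step 13**
Reactants: 19 the C6 allylic alcohol
Product: 20 (1(10)E,4R,5R,6S,7S,8R)-8-(tert-butyldimethylsilyloxy)-4,5-epoxygermacr-1(10)-en-6-ol
Conditions: VO(acac)2 (5 mol%), t-BuOOH (in decane), CH2Cl2, 0 °C
Reagents that add atoms: tert-butyl hydroperoxide, CC(C)(C)OO
Why: vanadium-catalysed hydroxyl-directed epoxidation reaches only C4=C5 (C1=C10 has no free hydroxyl nearby), and because 1,3-allylic strain with the C15 methyl keeps H6 in the alkene plane with C7 on the inner ring face and O6 on the outer face, oxygen should be delivered to the outer face syn to O6 to give the 4R,5R (threo) oxirane.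

**Step 14**
Reactants: 21 4-hydroxybenzoic acid
Product: 23 4-(tert-butyldimethylsilyloxy)benzoic acid, via bis-silylated benzoate 22 (not isolated)
Conditions: TBSCl, imidazole, DMF, rt; then AcOH/THF/H2O, rt
Reagents that add atoms: tert-butyldimethylsilyl chloride, CC(C)(C)[Si](C)(C)Cl
Why: exhaustive silylation followed by selective hydrolysis works because the silyl ester is far more labile to aqueous acid than the aryl silyl ether.

**Step 15**
Reactants: 20 the epoxy alcohol; 23 4-(tert-butyldimethylsilyloxy)benzoic acid
Product: 24 (1(10)E,4R,5R,6S,7S,8R)-8-(tert-butyldimethylsilyloxy)-4,5-epoxygermacr-1(10)-en-6-yl 4-(tert-butyldimethylsilyloxy)benzoate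
Conditions: EDC·HCl, DMAP, CH2Cl2, rt
Reagents that add atoms: none
Why: Steglich esterification acylates the C6 oxygen under near-neutral conditions that spare the oxirane, and the C6 configuration is retained because the C–O bond is not broken.

**Step 16**
Reactants: 24 the bis-silylated ester
Product: 25 (1(10)E,4R,5R,6S,7R,8R)-4,5-epoxy-8-hydroxygermacr-1(10)-en-6-yl 4-hydroxybenzoate (CNP0319712.1)
Conditions: Bu4NF buffered with AcOH (1:1), THF, 0 °C to rt
Reagents that add atoms: none
Why: fluoride-mediated desilylation removes the aryl and the C8 silyl ethers, and the acetic acid buffer should avoid both the free alkoxide that would cause acyl migration from O6 to O8 and the strong acid that would trigger transannular opening of the oxirane.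

**Compound list**
1 | (S)-4-benzyl-1,3-oxazolidin-2-one | O=C1N[C@@H](Cc2ccccc2)CO1 | starting material
2 | isovaleryl chloride | CC(C)CC(=O)Cl | starting material
3 | (S)-4-benzyl-3-(3-methylbutanoyl)-1,3-oxazolidin-2-one | CC(C)CC(=O)N1C(=O)OC[C@@H]1Cc1ccccc1 | intermediate
4 | (E)-3-methylpent-2-en-4-yn-1-ol | C#C/C(C)=C/CO | starting material
5 | (E)-3-methylpenta-2,4-dien-1-ol | C=C/C(C)=C/CO | intermediate
6 | (E)-3-methylpenta-2,4-dienal | C=C/C(C)=C/C=O | intermediate
7 | dibutylboron Z-enolate of 3 | CC(C)/C=C(\OB(CCCC)CCCC)N1C(=O)OC[C@@H]1Cc1ccccc1 | intermediate (not isolated)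
8 | (4S)-4-benzyl-3-[(2S,3R,4E)-3-hydroxy-5-methyl-2-(propan-2-yl)hepta-4,6-dienoyl]-1,3-oxazolidin-2-one | C=C/C(C)=C/[C@@H](O)[C@H](C(C)C)C(=O)N1C(=O)OC[C@@H]1Cc1ccccc1 | intermediate
9 | (2S,3R,4E)-3-hydroxy-N-methoxy-N,5-dimethyl-2-(propan-2-yl)hepta-4,6-dienamide | C=C/C(C)=C/[C@@H](O)[C@H](C(C)C)C(=O)N(C)OC | intermediate
10 | (2S,3R,4E)-N-methoxy-N,5-dimethyl-2-(propan-2-yl)-3-(triethylsilyloxy)hepta-4,6-dienamide | C=C/C(C)=C/[C@@H](O[Si](CC)(CC)CC)[C@H](C(C)C)C(=O)N(C)OC | intermediate
11 | (2S,3R,4E)-5-methyl-2-(propan-2-yl)-3-(triethylsilyloxy)hepta-4,6-dienal | C=C/C(C)=C/[C@@H](O[Si](CC)(CC)CC)[C@H](C(C)C)C=O | intermediate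
12 | allenylboronic acid pinacol ester (commercial; also accessible from propargyl bromide) | C=C=CB1OC(C)(C)C(C)(C)O1 | starting material
13 | (3E,5R,6R,7R)-3-methyl-6-(propan-2-yl)-5-(triethylsilyloxy)deca-1,3-dien-9-yn-7-ol | C=C/C(C)=C/[C@@H](O[Si](CC)(CC)CC)[C@H](C(C)C)[C@H](O)CC#C | intermediate
14 | tert-butyldimethyl{[(3E,5R,6R,7R)-3-methyl-6-(propan-2-yl)-5-(triethylsilyloxy)deca-1,3-dien-9-yn-7-yl]oxy}silane | C=C/C(C)=C/[C@@H](O[Si](CC)(CC)CC)[C@H](C(C)C)[C@H](O[Si](C)(C)C(C)(C)C)CC#C | intermediate
15 | E-alkenyldimethylalane from 14 | C=C/C(C)=C/[C@@H](O[Si](CC)(CC)CC)[C@H](C(C)C)[C@H](O[Si](C)(C)C(C)(C)C)C/C(C)=C/[Al](C)C | intermediate (not isolated)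
16 | tert-butyl{[(3E,5R,6R,7R,9E)-10-iodo-3,9-dimethyl-6-(propan-2-yl)-5-(triethylsilyloxy)deca-1,3,9-trien-7-yl]oxy}dimethylsilane | C=C/C(C)=C/[C@@H](O[Si](CC)(CC)CC)[C@H](C(C)C)[C@H](O[Si](C)(C)C(C)(C)C)C/C(C)=C/I | intermediate
17 | B-alkyl-9-BBN borane from 16 (boron on C2) | C1CCC2CCCC1B2CC/C(C)=C/[C@@H](O[Si](CC)(CC)CC)[C@H](C(C)C)[C@H](O[Si](C)(C)C(C)(C)C)C/C(C)=C/I | intermediate (not isolated)
18 | (1(10)E,4E,6R,7R,8R)-8-(tert-butyldimethylsilyloxy)-6-(triethylsilyloxy)germacra-1(10),4-diene | C/C1=C\CC/C(C)=C/[C@@H](O[Si](CC)(CC)CC)[C@H](C(C)C)[C@H](O[Si](C)(C)C(C)(C)C)C1 | intermediate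
19 | (1(10)E,4E,6R,7S,8R)-8-(tert-butyldimethylsilyloxy)germacra-1(10),4-dien-6-ol | C/C1=C\CC/C(C)=C/[C@@H](O)[C@H](C(C)C)[C@H](O[Si](C)(C)C(C)(C)C)C1 | intermediate
20 | (1(10)E,4R,5R,6S,7S,8R)-8-(tert-butyldimethylsilyloxy)-4,5-epoxygermacr-1(10)-en-6-ol | C/C1=C\CC[C@@]2(C)O[C@@H]2[C@@H](O)[C@H](C(C)C)[C@H](O[Si](C)(C)C(C)(C)C)C1 | intermediate
21 | 4-hydroxybenzoic acid | O=C(O)c1ccc(O)cc1 | starting material
22 | tert-butyldimethylsilyl 4-(tert-butyldimethylsilyloxy)benzoate | CC(C)(C)[Si](C)(C)Oc1ccc(cc1)C(=O)O[Si](C)(C)C(C)(C)C | intermediate (not isolated)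
23 | 4-(tert-butyldimethylsilyloxy)benzoic acid | CC(C)(C)[Si](C)(C)Oc1ccc(cc1)C(=O)O | intermediate
24 | (1(10)E,4R,5R,6S,7S,8R)-8-(tert-butyldimethylsilyloxy)-4,5-epoxygermacr-1(10)-en-6-yl 4-(tert-butyldimethylsilyloxy)benzoate | C/C1=C\CC[C@@]2(C)O[C@@H]2[C@@H](OC(=O)c2ccc(O[Si](C)(C)C(C)(C)C)cc2)[C@H](C(C)C)[C@H](O[Si](C)(C)C(C)(C)C)C1 | intermediate
25 | (1(10)E,4R,5R,6S,7R,8R)-4,5-epoxy-8-hydroxygermacr-1(10)-en-6-yl 4-hydroxybenzoate | C/C1=C\CC[C@@]2(C)O[C@@H]2[C@@H](OC(=O)c2ccc(O)cc2)[C@H](C(C)C)[C@H](O)C1 | target

**Totals and risks**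
Total step count: 16. Longest linear sequence: 14 steps (from 4 through steps 2–13, 15 and 16).

Steps most likely to fail:

1. Step 11. The strain of the ten-membered (E,E)-diene may slow the intramolecular transmetalation so that intermolecular coupling, protodeboronation or β-hydride elimination take over. The fallback sets out from 16 and changes the nucleophile from a borane made in the flask to an isolable halide-derived organozinc. Hydroboration to 17 and oxidation with NaBO3·4H2O would give primary alcohol F1, and I2, PPh3 and imidazole would convert it into primary iodide F2. Activated Zn dust in THF at 35 °C should insert only into the alkyl C–I bond to give alkylzinc iodide F3. Slow addition of F3 to Pd(PPh3)4 in THF at high dilution (intramolecular Negishi coupling, no base or water) would then close the same C1–C2 bond and return to the route at 18.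

2. Step 8. Facial selectivity may be poor if the catalyst and the α-branched aldehyde are mismatched, and the acid catalyst may partly remove the triethylsilyl group. The fallback sets out from 11 and moves the stereochemical decision from C–C bond formation to ketone reduction. Barbier propargylation (propargyl bromide, Zn, THF) would give homopropargylic alcohol epimer mixture F4. Dess–Martin oxidation buffered with NaHCO3 would give β,γ-ynone F5. Corey–Bakshi–Shibata reduction with the (S)-methyloxazaborolidine and catecholborane in toluene at −78 °C should deliver the 8R alcohol under reagent control and return to the route at 13.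

3. Step 13. The ring may populate the conformer that has O6 in the alkene plane and exposes the opposite face, giving the wrong epoxide diastereomer, or the vanadium Lewis acid may open the product transannularly. The fallback sets out from 16 and places the epoxidation in the open chain, where 1,3-allylic strain alone controls the face. Buffered HF·pyridine would give open-chain C6 alcohol F6. mCPBA with NaHCO3 in CH2Cl2 at 0 °C (hydrogen-bond-directed, threo-selective, and selective for the electron-rich trisubstituted C4=C5) would give open-chain epoxy alcohol F7. TESCl and imidazole would give triethylsilyl ether F8. Hydroboration with 9-BBN to borane F9 and the same palladium-catalysed ring closure would give macrocyclic epoxide F10, and buffered HF·pyridine would return to the route at 20.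

**Further compounds**
F1 | step 11 | (3E,5R,6R,7R,9E)-7-(tert-butyldimethylsilyloxy)-10-iodo-3,9-dimethyl-6-(propan-2-yl)-5-(triethylsilyloxy)deca-3,9-dien-1-ol | OCC/C(C)=C/[C@@H](O[Si](CC)(CC)CC)[C@H](C(C)C)[C@H](O[Si](C)(C)C(C)(C)C)C/C(C)=C/I
F2 | step 11 | primary iodide from F1 (iodine on C2 of the germacrane numbering) | ICC/C(C)=C/[C@@H](O[Si](CC)(CC)CC)[C@H](C(C)C)[C@H](O[Si](C)(C)C(C)(C)C)C/C(C)=C/I
F3 | step 11 | alkylzinc iodide from F2 (zinc on C2) | I[Zn]CC/C(C)=C/[C@@H](O[Si](CC)(CC)CC)[C@H](C(C)C)[C@H](O[Si](C)(C)C(C)(C)C)C/C(C)=C/I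
F4 | step 8 | (3E,5R,6R)-3-methyl-6-(propan-2-yl)-5-(triethylsilyloxy)deca-1,3-dien-9-yn-7-ol as a mixture of C7 epimers (C8 in germacrane numbering) | C=C/C(C)=C/[C@@H](O[Si](CC)(CC)CC)[C@H](C(C)C)C(O)CC#C
F5 | step 8 | (3E,5R,6S)-3-methyl-6-(propan-2-yl)-5-(triethylsilyloxy)deca-1,3-dien-9-yn-7-one | C=C/C(C)=C/[C@@H](O[Si](CC)(CC)CC)[C@H](C(C)C)C(=O)CC#C
F6 | step 13 | open-chain C6 alcohol from 16 (triethylsilyl group removed) | C=C/C(C)=C/[C@@H](O)[C@H](C(C)C)[C@H](O[Si](C)(C)C(C)(C)C)C/C(C)=C/I
F7 | step 13 | open-chain (4R,5R)-4,5-epoxy C6 alcohol (germacrane numbering) | C=C[C@@]1(C)O[C@@H]1[C@@H](O)[C@H](C(C)C)[C@H](O[Si](C)(C)C(C)(C)C)C/C(C)=C/I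
F8 | step 13 | triethylsilyl ether of F7 | C=C[C@@]1(C)O[C@@H]1[C@@H](O[Si](CC)(CC)CC)[C@H](C(C)C)[C@H](O[Si](C)(C)C(C)(C)C)C/C(C)=C/I
F9 | step 13 | B-alkyl-9-BBN borane from F8 (boron on C2) | C1CCC2CCCC1B2CC[C@@]1(C)O[C@@H]1[C@@H](O[Si](CC)(CC)CC)[C@H](C(C)C)[C@H](O[Si](C)(C)C(C)(C)C)C/C(C)=C/I
F10 | step 13 | (1(10)E,4R,5R)-8-(tert-butyldimethylsilyloxy)-4,5-epoxy-6-(triethylsilyloxy)germacr-1(10)-ene | C/C1=C\CC[C@@]2(C)O[C@@H]2[C@@H](O[Si](CC)(CC)CC)[C@H](C(C)C)[C@H](O[Si](C)(C)C(C)(C)C)C1
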